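## Retrosynthetic overview

1. The strategy rests on three adjacent oxygenated carbons in ring B: the C6 ketone, the C7 β-hydroxyl and the quaternary C8 α-acetate, with the ketol next to the C5 ring-fusion methine. This ketol is made last, by ruthenium-catalysed ketohydroxylation of a C6=C7 alkene. The acid-labile C14=C15 enol ether of ring D is carried as its C15 methyl acetal and released in the final step.
2. The 6-ene 8α-acetate comes from a 9α-hydroxy-7-ene by hydroxyl-directed epoxidation (C8–O α) and selenoxide transposition. C9 is set by vinyl addition to the convex face of a cis-fused 8-methyl-7-en-9-one.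
3. Ring C closes by 5-exo opening of a Sharpless epoxide at C13 by the 9α-hydroxyl, after the C13–C16 unit is joined by B-alkyl Suzuki coupling. Ring D follows by glycol cleavage, methoxymethylenation and acetal closure through the C16 hydroxyl.
4. The enone comes from the cis-decalin 8-keto-9-ester by a 1,2-carbonyl shift through the diosphenol triflate. Rings A and B form together in the cation–olefin bicyclisation of the neryl acetoacetate.
5. Ring order: A and B together, then C, then D.

Key step: step 21

Remark 1: Labdane numbering is used. β is the face of the C10 methyl group, which is the convex face of the cis-decalin.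
Remark 2: The bicyclisation gives a racemate. Absolute configuration enters with the Sharpless epoxidation, and the series built on the mirror-image decalin is removed as a diastereomer after ring C closure. SMILES of racemic compounds show the enantiomer that leads to the target.
Remark 3: C15 of the ring D acetals is a mixture of epimers of no consequence and is left undefined.

## Route

Step 1
Reactants: 1 nerol
Product: 2 neryl bromide
Conditions: PBr3, Et2O, −10 °C
Reagents that add atoms: phosphorus tribromide, BrP(Br)Br
Why: Bromination of a primary allylic alcohol through its phosphite ester (SN2 displacement by bromide) at low temperature should keep the Z geometry of the alkene.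

Step 2
Reactants: 3 methyl acetoacetate; 2 neryl bromide
Product: 5 methyl (6Z)-7,11-dimethyl-3-oxododeca-6,10-dienoate, via dianion 4 (not isolated)
Conditions: NaH, THF, 0 °C; n-BuLi, 0 °C; then 2, 0 °C to rt; dilute HCl
Reagents that add atoms: none
Why: γ-Alkylation of the acetoacetate dianion, in which the more basic terminal carbanion displaces the allylic bromide by SN2 without touching the Z alkene.

Step 3
Reactants: 5 methyl (6Z)-7,11-dimethyl-3-oxododeca-6,10-dienoate
Product: 6 (±)-cis-fused bicyclic β-keto ester (C8 ketone, C9 CO2Me, H5 and C10 methyl both β)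
Conditions: SnCl4, water-saturated CH2Cl2, 0 °C to rt
Reagents that add atoms: none
Why: Acid-induced cation–olefin bicyclisation ending at the enol carbon of the tin-chelated β-keto ester closes rings A and B at once; anti addition of C4 and C9 across the Z-configured C5=C10 alkene in a chair–chair array (Stork–Eschenmoser stereospecificity) should place H5 and the C10 methyl group cis, as a racemate.

Step 4
Reactants: 6 (±)-cis-fused bicyclic β-keto ester
Product: 7 (±)-9-hydroxy β-keto ester
Conditions: dimethyldioxirane, acetone, 0 °C
Reagents that add atoms: dimethyldioxirane, CC1(C)OO1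
Why: Electrophilic α-hydroxylation of the enol form of a β-keto ester by a dioxirane; the configuration at C9 does not matter because C9 becomes sp2 again in step 6.

Step 5
Reactants: 7 (±)-9-hydroxy β-keto ester
Product: 8 (±)-acyloin (9-hydroxy-8-ketone, in equilibrium with its ketol tautomer)
Conditions: LiCl, H2O, DMSO, 150 °C
Reagents that add atoms: none
Why: Krapcho dealkoxycarbonylation, in which chloride demethylates the hindered ester by SN2 at the methyl group, the β-keto carboxylate loses CO2 and the enediolate is protonated to the acyloin, whose tautomers and epimers all converge in the next step.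

Step 6
Reactants: 8 (±)-acyloin
Product: 10 (±)-diosphenol (8-hydroxy-7-en-9-one), via 8,9-dione 9 (not isolated)
Conditions: Dess–Martin periodinane, CH2Cl2, rt; then Et3N (cat.)
Reagents that add atoms: none
Why: Dess–Martin oxidation of the acyloin gives the 1,2-dione, which can enolise only toward C7 because C10 is quaternary, so a single diosphenol should result.

Step 7
Reactants: 10 (±)-diosphenol
Product: 11 (±)-8-triflyloxy-7-en-9-one
Conditions: Tf2O, pyridine, CH2Cl2, −78 to 0 °C
Reagents that add atoms: triflic anhydride, O=S(=O)(OS(=O)(=O)C(F)(F)F)C(F)(F)F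
Why: O-Sulfonylation of the acidic enol hydroxyl gives an α-triflyloxy enone that serves as the alkenyl electrophile for cross-coupling.

Step 8
Reactants: 11 (±)-8-triflyloxy-7-en-9-one
Product: 12 (±)-cis-fused 8-methyl-7-en-9-one
Conditions: MeB(OH)2, Pd(dppf)Cl2 (cat.), K2CO3, dioxane/H2O, 80 °C
Reagents that add atoms: methylboronic acid, CB(O)O
Why: Suzuki–Miyaura coupling of the alkenyl triflate installs the C8 methyl group (C17) and leaves the hindered ketone and the ring fusion untouched.

Step 9
Reactants: 12 (±)-cis-fused 8-methyl-7-en-9-one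
Product: 13 (±)-9α-hydroxy-9β-vinyl-8-methyl-7-ene
Conditions: CeCl3, CH2=CHMgBr, THF, −78 to 0 °C; aq NH4Cl
Reagents that add atoms: vinylmagnesium bromide, C=C[Mg]Br
Why: 1,2-Addition of a weakly basic organocerium reagent to a hindered enone without α-hydrogens; in either half-chair of the cis-decalin the α face of C9 is blocked (by the axial C1 methylene beside the carbonyl or by axial C4), so the vinyl group (C11, C12) should enter from the convex β face and leave the hydroxyl α.

Step 10
Reactants: 13 (±)-9α-hydroxy-9β-vinyl-8-methyl-7-ene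
Product: 14 (±)-7α,8α-epoxy-9α-ol
Conditions: VO(acac)2 (cat.), t-BuOOH, toluene, 0 °C to rt
Reagents that add atoms: tert-butyl hydroperoxide, CC(C)(C)OO
Why: Hydroxyl-directed epoxidation of an allylic alcohol, in which the vanadium alkoxide–peroxide complex delivers oxygen to the electron-rich trisubstituted C7=C8 bond on the face of the 9α-hydroxyl; this fixes the C8–O bond α (cis to the C9 oxygen) and spares the monosubstituted vinyl group.

Step 11
Reactants: 14 (±)-7α,8α-epoxy-9α-ol
Product: 17 (±)-6-ene-8α,9α-diol, via hydroxy selenide 15 (not isolated), via selenoxide 16 (not isolated)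
Conditions: (PhSe)2, NaBH4, EtOH, reflux; then THF, pyridine, 30% H2O2, 0 °C to rt
Reagents that add atoms: none
Why: Organoselenium conversion of an epoxide into an allylic alcohol, in which benzeneselenolate opens the epoxide trans-diaxially by SN2 at the less substituted C7 from the β face, and the selenoxide then eliminates syn, which can only run toward C6 because C8 carries no hydrogen; C8 keeps its configuration.

Step 12
Reactants: 17 (±)-6-ene-8α,9α-diol
Product: 18 (±)-8α-acetoxy-9α-hydroxy-9β-vinyl-6-ene
Conditions: Ac2O, DMAP, Et3N, CH2Cl2, 40 °C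
Reagents that add atoms: acetic anhydride, CC(=O)OC(C)=O
Why: DMAP-catalysed acylation should pick the tertiary allylic 8-hydroxyl, whose neighbours include a methyl group and an sp2 carbon, over the 9-hydroxyl held between two quaternary carbons.

Step 13
Reactants: 19 but-2-yne-1,4-diol
Product: 20 4-(tert-butyldimethylsilyloxy)but-2-yn-1-ol
Conditions: TBSCl (limiting), imidazole, THF, 0 °C to rt, excess 19
Reagents that add atoms: tert-butyldimethylsilyl chloride, CC(C)(C)[Si](C)(C)Cl
Why: Statistical monosilylation of a symmetrical diol used in excess.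

Step 14
Reactants: 20 4-(tert-butyldimethylsilyloxy)but-2-yn-1-ol
Product: 22 (2Z)-4-(tert-butyldimethylsilyloxy)-3-iodobut-2-en-1-ol, via alkenyl alanate 21 (not isolated)
Conditions: NaAlH2(OCH2CH2OMe)2, THF, 0 °C to rt; EtOAc; then N-iodosuccinimide, −78 °C
Reagents that add atoms: N-iodosuccinimide, O=C1CCC(=O)N1I
Why: Hydroxyl-directed trans-hydroalumination of a propargylic alcohol places aluminium on the distal alkyne carbon in a five-membered alanate, and iodinolysis with retention should give the Z-iodide regio- and stereospecifically.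

Step 15
Reactants: 18 (±)-8α-acetoxy-9α-hydroxy-9β-vinyl-6-ene; 22 (2Z)-4-(tert-butyldimethylsilyloxy)-3-iodobut-2-en-1-ol
Product: 24 (±)-(13E)-allylic alcohol (C9–C11H2–C12H2–C13(CH2OTBS)=C14H–C15H2OH), via alkylborane 23 (not isolated)
Conditions: 9-BBN, THF, rt; then 22, Pd(dppf)Cl2 (cat.), AsPh3, Cs2CO3, DMF/H2O, rt
Reagents that add atoms: none
Why: Anti-Markovnikov hydroboration of the only monosubstituted alkene followed by B-alkyl Suzuki–Miyaura coupling, which keeps the iodide geometry (C12 ends cis to C15); oxidative addition to the alkenyl iodide should outrun ionisation of the hindered tertiary allylic acetate by zerovalent palladium.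

Step 16
Reactants: 24 (±)-(13E)-allylic alcohol
Product: 25 (13S,14S)-13,14-epoxy-15-ol
Conditions: Ti(OiPr)4 (cat.), L-(+)-diethyl tartrate, t-BuOOH, 4 Å MS, CH2Cl2, −20 °C
Reagents that add atoms: tert-butyl hydroperoxide, CC(C)(C)OO
Why: Sharpless asymmetric epoxidation of a 3,3-disubstituted primary allylic alcohol sets C13 and C14 by reagent control (same sense as geraniol with the L-(+)-tartrate) independently of the remote decalin, so the two enantiomers of 24 become two diastereomers that are carried on together.

Step 17
Reactants: 25 (13S,14S)-13,14-epoxy-15-ol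
Product: 26 9α,13-epoxy spiro ether (13R,14S)-14,15-diol, single enantiomer after chromatography
Conditions: camphorsulfonic acid (cat.), CH2Cl2, 0 °C; chromatography
Reagents that add atoms: none
Why: Acid-catalysed 5-exo-tet opening of the epoxide at its tertiary carbon C13 by the 9α-hydroxyl, with inversion, closes ring C and places C16 cis to C10 across that ring; the C14 and C16 arms differ from the outset, and the spiro diastereomer built on the mirror-image decalin is removed here.

Step 18
Reactants: 26 9α,13-epoxy spiro ether 14,15-diol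
Product: 27 C14 aldehyde
Conditions: NaIO4, THF/pH 7 buffer, 0 °C to rt
Reagents that add atoms: none
Why: Malaprade glycol cleavage removes C15 and the no longer needed C14 stereocentre and gives an α-alkoxy aldehyde on quaternary C13 that cannot epimerise.

Step 19
Reactants: 27 C14 aldehyde
Product: 28 methyl enol ether (C14H=C15H–OMe, E/Z mixture)
Conditions: Ph3P(CH2OMe)Cl, KN(SiMe3)2, THF, 0 °C; then 27, −78 to 0 °C
Reagents that add atoms: (methoxymethyl)triphenylphosphonium chloride, COC[P+](c1ccccc1)(c1ccccc1)c1ccccc1.[Cl-]
Why: Wittig methoxymethylenation returns C15 at the aldehyde oxidation level; the aldehyde has no α-hydrogen and the hindered tertiary acetate should survive the ylide at low temperature.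

Step 20
Reactants: 28 methyl enol ether
Product: 30 6-ene 8α-acetate with rings C and D closed, ring D as C15 methyl acetal, via hydroxy dimethyl acetal 29 (not isolated)
Conditions: camphorsulfonic acid (cat.), MeOH, rt
Reagents that add atoms: methanol, CO
Why: Acid-catalysed addition of methanol to the enol ether, methanolysis of the primary silyl ether and transacetalisation (5-exo-trig attack of the C16 hydroxyl on the C15 oxocarbenium ion) close ring D; C13 is not involved.

Step 21
Reactants: 30 6-ene 8α-acetate with ring D as methyl acetal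
Product: 32 6-keto-7β-hydroxy-8α-acetate with ring D as methyl acetal, via ruthenate ester 31 (not isolated)
Conditions: RuCl3 (1 mol %), KHSO5 (as 2KHSO5·KHSO4·K2SO4), NaHCO3, EtOAc/MeCN/H2O, rt, short reaction time
Reagents that add atoms: potassium peroxymonosulfate, [K+].[O-]S(=O)(=O)OO
Why: RuO4 (octavalent ruthenium oxide, formed in the flask) cycloadds suprafacially to the C6=C7 π bond, and the five-membered diolate 31 of hexavalent ruthenium takes up peroxymonosulfate at the metal and sheds one carbinol hydrogen, which turns that carbon into a carbonyl group and frees the neighbouring C–O bond as a hydroxyl of unchanged geometry. The closest known reaction is the ruthenium-catalysed ketohydroxylation of 1,2-disubstituted and cyclic alkenes to α-hydroxy ketones, with OsO4 dihydroxylation anti to an allylic ester as the stereochemical model. No ring is closed; the two new bonds to the skeleton are the C6 carbonyl and C7–O. The one new stereocentre, C7, is fixed by the face of attack: the α face is the concave face of the cis-decalin, covered by ring A (axial C1 methylene) and by the pseudo-axial C8 acetate, so the oxide should approach from the convex β face and leave the hydroxyl β, trans to the acetate. The step also needs regioselectivity for the C6 carbonyl, which should follow from the more hydridic and more accessible C6–H, since C7–H is deactivated by the acetoxy-bearing quaternary C8 next to it. Chemoselectivity over glycol cleavage and over the ether and acetal C–H bonds of rings C and D rests on the low catalyst loading, the NaHCO3 buffer and the short reaction time, which also protect the epimerisable C5.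

Step 22
Reactants: 32 6-keto-7β-hydroxy-8α-acetate with ring D as methyl acetal
Product: 35 target CNP0275274.1, via silyl ether acetal 33 (not isolated), via silylated enol ether 34 (not isolated)
Conditions: Me3SiOTf, iPr2NEt, CH2Cl2, −20 to 0 °C; then Bu4NF/AcOH, THF, 0 °C
Reagents that add atoms: none
Why: Acetal-to-enol-ether elimination, in which the silyl triflate ionises the C15 methoxy group to the ring D oxocarbenium ion and the hindered amine removes a C14 proton; the C7 hydroxyl is silylated in passing and freed by buffered fluoride, a medium neither acidic for the enol ether nor basic for C5 and C7.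

## Compound list

1 | nerol, (2Z)-3,7-dimethylocta-2,6-dien-1-ol | CC(C)=CCC/C(C)=C\CO | starting material
2 | neryl bromide | CC(C)=CCC/C(C)=C\CBr | intermediate
3 | methyl acetoacetate | COC(=O)CC(C)=O | starting material
4 | sodium lithium dianion of methyl acetoacetate | [Na+].[Li+].COC(=O)[CH-]C(=O)[CH2-] | intermediate
5 | methyl (6Z)-7,11-dimethyl-3-oxododeca-6,10-dienoate | COC(=O)CC(=O)CC/C=C(\CCC=C(C)C)C | intermediate
6 | (±)-methyl cis-5,5,8a-trimethyl-2-oxodecahydronaphthalene-1-carboxylate (8-ketone, 9-CO2Me, 5βH, 10β-Me; C9 epimers and enol) | O=C1CC[C@@H]2C(C)(C)CCC[C@]2(C)C1C(=O)OC | intermediate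
7 | (±)-9-hydroxy derivative of 6 (C9 undefined) | O=C1CC[C@@H]2C(C)(C)CCC[C@]2(C)C1(O)C(=O)OC | intermediate
8 | (±)-cis-decalin acyloin, 9-hydroxy-8-ketone (with ketol tautomer) | O=C1CC[C@@H]2C(C)(C)CCC[C@]2(C)C1O | intermediate
9 | (±)-cis-decalin-8,9-dione | O=C1CC[C@@H]2C(C)(C)CCC[C@]2(C)C1=O | intermediate
10 | (±)-diosphenol, 8-hydroxy-7-en-9-one | OC1=CC[C@@H]2C(C)(C)CCC[C@]2(C)C1=O | intermediate
11 | (±)-8-triflyloxy-7-en-9-one | O=S(=O)(OC1=CC[C@@H]2C(C)(C)CCC[C@]2(C)C1=O)C(F)(F)F | intermediate
12 | (±)-cis-fused 8-methyl-7-en-9-one | CC1=CC[C@@H]2C(C)(C)CCC[C@]2(C)C1=O | intermediate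
13 | (±)-9α-hydroxy-9β-vinyl-8-methyl-7-ene | CC1=CC[C@@H]2C(C)(C)CCC[C@]2(C)[C@@]1(O)C=C | intermediate
14 | (±)-7α,8α-epoxy-9α-hydroxy-9β-vinyl compound | C[C@@]12O[C@@H]1C[C@@H]3C(C)(C)CCC[C@]3(C)[C@@]2(O)C=C | intermediate
15 | (±)-7β-phenylselanyl-8α,9α-diol | C[C@@]1(O)[C@@H]([Se]c3ccccc3)C[C@@H]2C(C)(C)CCC[C@]2(C)[C@@]1(O)C=C | intermediate
16 | (±)-selenoxide of 15 | C[C@@]1(O)[C@@H]([Se](=O)c3ccccc3)C[C@@H]2C(C)(C)CCC[C@]2(C)[C@@]1(O)C=C | intermediate
17 | (±)-6-ene-8α,9α-diol (8β-Me, 9β-vinyl) | C[C@@]1(O)C=C[C@@H]2C(C)(C)CCC[C@]2(C)[C@@]1(O)C=C | intermediate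
18 | (±)-8α-acetoxy-9α-hydroxy-9β-vinyl-6-ene | CC(=O)O[C@]1(C)C=C[C@@H]2C(C)(C)CCC[C@]2(C)[C@@]1(O)C=C | intermediate
19 | but-2-yne-1,4-diol | OCC#CCO | starting material
20 | 4-(tert-butyldimethylsilyloxy)but-2-yn-1-ol | CC(C)(C)[Si](C)(C)OCC#CCO | intermediate
21 | cyclic sodium alkenyl alanate from 20 | [Na+].COCCO[Al-]1(OCCOC)OCC=C1CO[Si](C)(C)C(C)(C)C | intermediate
22 | (2Z)-4-(tert-butyldimethylsilyloxy)-3-iodobut-2-en-1-ol | OC/C=C(\I)CO[Si](C)(C)C(C)(C)C | intermediate
23 | (±)-C12 B-alkyl-9-borabicyclononane from 18 | CC(=O)O[C@]1(C)C=C[C@@H]2C(C)(C)CCC[C@]2(C)[C@@]1(O)CCB3C4CCCC3CCC4 | intermediate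
24 | (±)-(13E)-allylic alcohol, C12 cis to C15 | CC(=O)O[C@]1(C)C=C[C@@H]2C(C)(C)CCC[C@]2(C)[C@@]1(O)CC/C(CO[Si](C)(C)C(C)(C)C)=C\CO | intermediate
25 | (13S,14S)-13,14-epoxy-15-ol | CC(=O)O[C@]1(C)C=C[C@@H]2C(C)(C)CCC[C@]2(C)[C@@]1(O)CC[C@@]3(CO[Si](C)(C)C(C)(C)C)O[C@H]3CO | intermediate
26 | 9α,13-epoxy spiro ether, (13R,14S)-14,15-diol, C16 as TBS ether cis to C10 across ring C | CC(=O)O[C@]1(C)C=C[C@@H]2C(C)(C)CCC[C@]2(C)[C@@]12CC[C@@](CO[Si](C)(C)C(C)(C)C)([C@@H](O)CO)O2 | intermediate
27 | C14 aldehyde | CC(=O)O[C@]1(C)C=C[C@@H]2C(C)(C)CCC[C@]2(C)[C@@]12CC[C@@](CO[Si](C)(C)C(C)(C)C)(C=O)O2 | intermediate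
28 | C14=C15 methyl enol ether (E/Z) | CC(=O)O[C@]1(C)C=C[C@@H]2C(C)(C)CCC[C@]2(C)[C@@]12CC[C@@](CO[Si](C)(C)C(C)(C)C)(C=COC)O2 | intermediate
29 | 16-hydroxy C15 dimethyl acetal | CC(=O)O[C@]1(C)C=C[C@@H]2C(C)(C)CCC[C@]2(C)[C@@]12CC[C@@](CO)(CC(OC)OC)O2 | intermediate
30 | 6-ene 8α-acetate, ring D as methyl acetal (key-step precursor) | CC(=O)O[C@]1(C)C=C[C@@H]2C(C)(C)CCC[C@]2(C)[C@@]12CC[C@@]1(CC(OC)OC1)O2 | intermediate
31 | 6β,7β-cyclic ruthenate ester | CC(=O)O[C@]1(C)[C@H]3O[Ru](=O)(=O)O[C@H]3[C@@H]2C(C)(C)CCC[C@]2(C)[C@@]12CC[C@@]1(CC(OC)OC1)O2 | intermediate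
32 | 6-keto-7β-hydroxy-8α-acetate, ring D as methyl acetal (key-step product) | CC(=O)O[C@]1(C)[C@@H](O)C(=O)[C@@H]2C(C)(C)CCC[C@]2(C)[C@@]12CC[C@@]1(CC(OC)OC1)O2 | intermediate
33 | 7-O-trimethylsilyl ether of 32 | CC(=O)O[C@]1(C)[C@@H](O[Si](C)(C)C)C(=O)[C@@H]2C(C)(C)CCC[C@]2(C)[C@@]12CC[C@@]1(CC(OC)OC1)O2 | intermediate
34 | 7-O-trimethylsilyl ether of the target | CC(=O)O[C@]1(C)[C@@H](O[Si](C)(C)C)C(=O)[C@@H]2C(C)(C)CCC[C@]2(C)[C@@]12CC[C@@]1(C=COC1)O2 | intermediate
35 | CNP0275274.1 | CC(=O)O[C@]1(C)[C@@H](O)C(=O)[C@@H]2C(C)(C)CCC[C@]2(C)[C@@]12CC[C@@]1(C=COC1)O2 | target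

## Step count and risks

Total steps: 22. Longest linear sequence: 20 steps (nerol to target, steps 1–12 and 15–22).

Steps most likely to fail:

1. **Step 21.** The hindered alkene may react slowly. The diolate may collapse toward the C7 ketone. The glycol may be cleaved, or the acetal and ether C–H bonds of rings C and D may be oxidised.
   Fallback: the two oxidation events are separated. Starting from 30, catalytic OsO4 with N-methylmorpholine N-oxide in acetone/water should dihydroxylate the convex face and give the 6β,7β-diol F1. A sterically governed mono-oxidation (one equivalent of Dess–Martin periodinane, or TEMPO with PhI(OAc)2) should then take the more accessible C6 carbinol. The route is rejoined at 32.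

2. **Step 22.** The silyl triflate may activate the ring C oxygen once the enol ether is present, which opens ring C and aromatises ring D to a furan. The C6 ketone may also be converted into a silyl enol ether, with loss of configuration at C5 or C7 on desilylation.
   Fallback: a neutral thermal elimination replaces the Lewis-acid ionisation. Starting from 32, exchange of the C15 methoxy group with PhSeH and BF3·OEt2 at −78 °C, before any enol ether exists, would give the 15-phenylselanyl ether F2. One equivalent of mCPBA at −78 °C gives the selenoxide F3. On warming with iPr2NEt, F3 undergoes syn elimination toward C14 and arrives directly at 35.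

3. **Step 10.** Oxygen delivery to the concave α face may be slow, so that unselective epoxidation, attack at the vinyl group or oxidative transposition of the tertiary bis-allylic alcohol competes.
   Fallback: the oxygen is delivered from a tether while the external electrophile uses the open face. Starting from 13, deprotonation with n-BuLi, carboxylation with CO2 and treatment with I2 should form the iodonium ion on the convex β face and close the carbonate onto C8 from the α face. This gives the 7β-iodo 8α,9α-cyclic carbonate F4. DBU in hot toluene removes hydrogen iodide by anti elimination toward C6 to give the 6-ene cyclic carbonate F5. K2CO3 in MeOH then cleaves the carbonate, and the route is rejoined at 17.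

Further compounds
F1 | step 21 | 6β,7β-diol 8α-acetate with ring D as methyl acetal | CC(=O)O[C@]1(C)[C@@H](O)[C@@H](O)[C@@H]2C(C)(C)CCC[C@]2(C)[C@@]12CC[C@@]1(CC(OC)OC1)O2
F2 | step 22 | 6-keto-7β-hydroxy-8α-acetate with a 15-phenylselanyl ring D | CC(=O)O[C@]1(C)[C@@H](O)C(=O)[C@@H]2C(C)(C)CCC[C@]2(C)[C@@]12CC[C@@]1(CC([Se]c3ccccc3)OC1)O2
F3 | step 22 | selenoxide of F2 | CC(=O)O[C@]1(C)[C@@H](O)C(=O)[C@@H]2C(C)(C)CCC[C@]2(C)[C@@]12CC[C@@]1(CC([Se](=O)c3ccccc3)OC1)O2
F4 | step 10 | (±)-7β-iodo 8α,9α-cyclic carbonate | C[C@@]1(OC3=O)[C@@H](I)C[C@@H]2C(C)(C)CCC[C@]2(C)[C@@]1(O3)C=C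
F5 | step 10 | (±)-6-ene 8α,9α-cyclic carbonate | C[C@@]1(OC3=O)C=C[C@@H]2C(C)(C)CCC[C@]2(C)[C@@]1(O3)C=C
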